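## Retrosynthetic overview

1. C50 = C20 + C10 + C20. Two Wittig olefinations on a C10 trienedial (C11=C12 first, C11'=C12' last) join an acyclic-end C20 phosphonium salt and an ε-end C20 phosphonium salt. Global desilylation ends the route.
2. Enabling feature: in ring A (C1'–C6') the C4'=C5' double bond lies β,γ to C6'. C4'–C5'–C6' is therefore an allyl triad and C4'=C5'–C6'–C7'=C8' a skipped diene, so the C6'–C7' bond is the retron of a [2,3]-shift of a carbon chain from an oxygen on C4' to C6'.
3. Key disconnection C6'–C7': ring-A allylic alcohol (C4'–OH cis to the C2' chain, C5'=C6') plus a C6 dienyl bromide (C7'–C11'). O-alkylation and [2,3]-Wittig rearrangement in one flask form C6'–C7', set C6' on the hindered face and place the alkene at C4'=C5'. Ionisation and PPh3 capture at C11' then give the ε-end salt.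
4. Ring A is the only ring and is made first (Robinson annulation, then dehydrogenation to the cross-conjugated dienone). C2' is set by Rh-catalysed asymmetric vinyl addition, and C4' (Luche reduction) and C6' (key step) are relayed from it.
5. The C2 stereocentre is bought with a lavandulyl monoterpene alcohol. Markovnikov hydration, oxidation and two C5 Horner–Wadsworth–Emmons cycles give the acyclic-end salt.

Key step: step 10

Remark: carotenoid numbering is used throughout (unprimed C1–C20 for the acyclic half, primed numbers for the ring half, C1''–C4'' for the chain on C2', ring A = C1'–C6'), and every compound marked as starting material is taken to be purchasable in the stated isomeric form.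

## Route

Step 1
Reactants: 1 2-methylpropanal; 2 pent-1-en-3-one
Product: 3 2,4,4-trimethylcyclohex-2-en-1-one
Conditions: H2SO4 (cat.), toluene, reflux, Dean–Stark trap
Reagents that add atoms: none
Why: Acid-catalysed Robinson annulation: the enol of 1 adds to 2 (Michael addition) and the 1,5-keto aldehyde closes ring A by intramolecular aldol condensation, which installs the C1' gem-dimethyl group, the C5' methyl group and the C4' carbonyl group at once without any stereocentre.

Step 2
Reactants: 3 2,4,4-trimethylcyclohex-2-en-1-one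
Product: 4 2,4,4-trimethylcyclohexa-2,5-dien-1-one
Conditions: DDQ, 1,4-dioxane, reflux
Reagents that add atoms: none
Why: DDQ dehydrogenation of a cyclohexenone through its cross-conjugated enol; the quaternary C1' blocks aromatisation, so the reaction should stop at the cross-conjugated dienone.

Step 3
Reactants: 4 2,4,4-trimethylcyclohexa-2,5-dien-1-one
Product: 5 (5R)-2,4,4-trimethyl-5-vinylcyclohex-2-en-1-one
Conditions: [Rh(cod)2]BF4 (3 mol %), (R)-BINAP (3.3 mol %), toluene/H2O 10:1, 100 °C
Reagents that add atoms: potassium vinyltrifluoroborate, [K+].C=C[B-](F)(F)F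
Why: Hayashi–Miyaura reaction (rhodium-catalysed asymmetric 1,4-addition): the vinylrhodium–BINAP species inserts the unsubstituted enone arm of 4 in preference to the α-methyl-substituted arm, and the ligand selects the enone face, which sets C2' (5R here), the only stereocentre of ring A made by catalysis.

Step 4
Reactants: 5 (5R)-2,4,4-trimethyl-5-vinylcyclohex-2-en-1-one
Product: 6 [(1S)-2,2,4-trimethyl-5-oxocyclohex-3-en-1-yl]acetaldehyde
Conditions: PdCl2(PhCN)2 (cat.), CuCl2·2H2O (cat.), AgNO2 (cat.), O2 (1 atm), t-BuOH/MeNO2 15:1, rt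
Reagents that add atoms: dioxygen, O=O
Why: Nitrite-modified, aldehyde-selective (anti-Markovnikov) Wacker oxidation of a terminal alkene; the electron-poor trisubstituted enone alkene is not a substrate and C2' is not touched.

Step 5
Reactants: 6 [(1S)-2,2,4-trimethyl-5-oxocyclohex-3-en-1-yl]acetaldehyde
Product: 7 (2E)-2-methyl-4-[(1S)-2,2,4-trimethyl-5-oxocyclohex-3-en-1-yl]but-2-enal
Conditions: toluene, 90 °C
Reagents that add atoms: 2-(triphenylphosphoranylidene)propanal, CC(C=O)=P(c1ccccc1)(c1ccccc1)c1ccccc1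
Why: Wittig olefination with a stabilised ylide, which reacts with the aldehyde only (not with the hindered enone carbonyl) and gives the E-trisubstituted enal C2''=C3''.

Step 6
Reactants: 7 (2E)-2-methyl-4-[(1S)-2,2,4-trimethyl-5-oxocyclohex-3-en-1-yl]but-2-enal
Product: 8 (1R,5S)-5-[(2E)-4-hydroxy-3-methylbut-2-en-1-yl]-2,4,4-trimethylcyclohex-2-en-1-ol
Conditions: NaBH4, CeCl3·7H2O, MeOH, −78 → 0 °C
Reagents that add atoms: none
Why: Luche reduction: both carbonyl groups are reduced 1,2, and axial hydride attack on the half-chair enone that carries the C2' chain equatorial gives the pseudo-equatorial C4' alcohol cis to that chain (substrate control from C2', as in other 5-substituted cyclohex-2-enones).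

Step 7
Reactants: 8 (1R,5S)-5-[(2E)-4-hydroxy-3-methylbut-2-en-1-yl]-2,4,4-trimethylcyclohex-2-en-1-ol
Product: 9 (1R,5S)-5-{(2E)-4-[(tert-butyldiphenylsilyl)oxy]-3-methylbut-2-en-1-yl}-2,4,4-trimethylcyclohex-2-en-1-ol
Conditions: TBDPSCl (1.05 equiv), imidazole, CH2Cl2, −20 → 0 °C
Reagents that add atoms: tert-butyl(chloro)diphenylsilane, CC(C)(C)[Si](Cl)(c1ccccc1)c1ccccc1
Why: Steric differentiation in silyl ether formation: the bulky chlorosilane reacts with the primary allylic alcohol much faster than with the secondary C4' alcohol flanked by the C5' methyl group.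

Step 8
Reactants: 10 (2E)-3-methylpent-2-en-4-yn-1-ol
Product: 11 (2E)-3-methylpenta-2,4-dien-1-ol
Conditions: H2 (1 atm), Pd/CaCO3 poisoned with Pb(OAc)2, quinoline, hexane/EtOAc, 0 °C
Reagents that add atoms: none
Why: Semihydrogenation of the terminal alkyne over the lead-poisoned palladium catalyst (Lindlar type) stops at the vinyl group and should leave the trisubstituted alkene and its E geometry untouched.

Step 9
Reactants: 11 (2E)-3-methylpenta-2,4-dien-1-ol
Product: 12 (3E)-5-bromo-3-methylpenta-1,3-diene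
Conditions: PBr3, Et2O, −10 °C
Reagents that add atoms: phosphorus tribromide, BrP(Br)Br
Why: SN2 bromination of a primary allylic alcohol through its phosphite ester at low temperature, which keeps the E-diene unit in place.

Step 10
Reactants: 9 (1R,5S)-5-{(2E)-4-[(tert-butyldiphenylsilyl)oxy]-3-methylbut-2-en-1-yl}-2,4,4-trimethylcyclohex-2-en-1-ol; 12 (3E)-5-bromo-3-methylpenta-1,3-diene
Product: 15 (2E)-1-[(1R,5R)-5-{(2E)-4-[(tert-butyldiphenylsilyl)oxy]-3-methylbut-2-en-1-yl}-2,6,6-trimethylcyclohex-2-en-1-yl]-3-methylpenta-2,4-dien-1-ol (both C7' carbinol epimers), via bis-allylic ether 13 (not isolated), via C7'-lithiated ether 14 (not isolated)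
Conditions: KH, THF, 0 °C; 12, 0 °C → rt; then n-BuLi, −78 → −20 °C; H2O
Reagents that add atoms: none
Why: The potassium alkoxide of 9 is O-alkylated by the allylic bromide 12 (Williamson ether synthesis) to give 13, whose C7'H2 group is activated both by the ether oxygen and by the pentadienyl π-system and is therefore the site lithiated by n-BuLi to give 14. Compound 14 undergoes a concerted suprafacial [2,3]-Wittig rearrangement through a five-membered envelope transition state (O, C4', C5', C6', C7') in which C4'–O breaks, C6'–C7' forms and the ring double bond moves from C5'=C6' to C4'=C5'; the closest known reaction type is the [2,3]-Wittig rearrangement of cyclohex-2-enyl allyl and propargyl ethers. No ring is closed. C6' is controlled by 1,3-chirality transfer, because the carbanion is tied to the oxygen on C4' and can reach C6' only on that face, cis to the C2' chain, which is the face an untethered nucleophile would avoid; the C7' carbinol centre is set only loosely by the exo or endo position of the dienyl group and is erased in step 11. The step needs deprotonation at C7' rather than at C4'–H or the C9' methyl group, [2,3]- rather than [1,2]- or [1,4]-shift, and no drift of the new alkene into conjugation. These are secured by the double activation of C7'H2, by the low temperature together with an accessible conformer that has C4'–O pseudoaxial (the gem-dimethyl group lowers the equatorial preference of the C2' chain), and by the irreversible formation of the alkoxide.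

Step 11
Reactants: 15 (2E)-1-[(1R,5R)-5-{(2E)-4-[(tert-butyldiphenylsilyl)oxy]-3-methylbut-2-en-1-yl}-2,6,6-trimethylcyclohex-2-en-1-yl]-3-methylpenta-2,4-dien-1-ol
Product: 16 [(2E,4E)-5-[(1R,5R)-5-{(2E)-4-[(tert-butyldiphenylsilyl)oxy]-3-methylbut-2-en-1-yl}-2,6,6-trimethylcyclohex-2-en-1-yl]-3-methylpenta-2,4-dien-1-yl]triphenylphosphonium bromide
Conditions: PPh3·HBr, CH2Cl2, 0 °C → rt
Reagents that add atoms: triphenylphosphine hydrobromide, [Br-].c1ccccc1[PH+](c1ccccc1)c1ccccc1
Why: Allylic ionisation and phosphine capture (SN1' type, the reaction used for vinyl carbinols of the ionone series): loss of water from C7' gives the C7'–C11' pentadienyl cation, which PPh3 traps at the unhindered terminus C11' to give the conjugated (7'E,9'E)-diene, while C6', C2' and the ε-alkene are not involved and the TBDPS ether should survive the weak acid.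

Step 12
Reactants: 17 (2R)-5-methyl-2-(prop-1-en-2-yl)hex-4-en-1-ol ((R)-lavandulol)
Product: 18 (2S)-2-(2-hydroxypropan-2-yl)-5-methylhex-4-en-1-ol
Conditions: Co(acac)2 (cat.), PhSiH3, O2 (1 atm), THF, rt
Reagents that add atoms: dioxygen, O=O
Why: Mukaiyama hydration (cobalt-hydride hydrogen-atom transfer, O2 capture of the tertiary radical): hydrogen-atom transfer should be faster to the unhindered 1,1-disubstituted isopropenyl group than to the trisubstituted prenyl alkene, gives the Markovnikov tertiary alcohol at C1 and leaves the bought C2 stereocentre untouched.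

Step 13
Reactants: 18 (2S)-2-(2-hydroxypropan-2-yl)-5-methylhex-4-en-1-ol
Product: 19 bis(triethylsilyl) ether of 18 (2S)
Conditions: TESOTf, 2,6-lutidine, CH2Cl2, 0 °C
Reagents that add atoms: triethylsilyl trifluoromethanesulfonate, CC[Si](CC)(CC)OS(=O)(=O)C(F)(F)F
Why: Silyl ether formation with the reactive triflate, which also silylates the hindered tertiary alcohol and so blocks retro-aldol cleavage at the later β-oxy aldehyde stage.

Step 14
Reactants: 19 bis(triethylsilyl) ether of 18
Product: 20 (2R)-5-methyl-2-{2-[(triethylsilyl)oxy]propan-2-yl}hex-4-enal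
Conditions: (COCl)2, DMSO, CH2Cl2, −78 → −30 °C; Et3N, −78 → 0 °C
Reagents that add atoms: none
Why: Swern oxidation applied to a bis-TES ether: the activated sulfoxide cleaves and oxidises the unhindered primary TES ether directly to the aldehyde, the tertiary TES ether is inert, and the low temperature should prevent epimerisation at C2.

Step 15
Reactants: 20 (2R)-5-methyl-2-{2-[(triethylsilyl)oxy]propan-2-yl}hex-4-enal
Product: 21 (2E,4E,6S)-3,9-dimethyl-6-{2-[(triethylsilyl)oxy]propan-2-yl}deca-2,4,8-trienenitrile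
Conditions: LiN(SiMe3)2, THF, −78 → 0 °C
Reagents that add atoms: diethyl [(2E)-3-cyano-2-methylprop-2-en-1-yl]phosphonate, CCOP(=O)(OCC)C/C(C)=C/C#N
Why: Horner–Wadsworth–Emmons olefination with a vinylogous cyano-stabilised phosphonate anion, weakly basic enough to spare the α-stereocentre C2, forms C3=C4 with E selectivity and brings in C4–C7 together with the C5 methyl group.

Step 16
Reactants: 21 (2E,4E,6S)-3,9-dimethyl-6-{2-[(triethylsilyl)oxy]propan-2-yl}deca-2,4,8-trienenitrile
Product: 22 (2E,4E,6S)-3,9-dimethyl-6-{2-[(triethylsilyl)oxy]propan-2-yl}deca-2,4,8-trienal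
Conditions: i-Bu2AlH, toluene, −78 °C; then wet SiO2
Reagents that add atoms: water, O
Why: Partial reduction of a conjugated nitrile with one hydride equivalent followed by hydrolysis on work-up stops at the aldehyde oxidation level, and the silyl ether and the alkenes are inert at low temperature.

Step 17
Reactants: 22 (2E,4E,6S)-3,9-dimethyl-6-{2-[(triethylsilyl)oxy]propan-2-yl}deca-2,4,8-trienal
Product: 23 ethyl (2E,4E,6E,8E,10S)-3,7,13-trimethyl-10-{2-[(triethylsilyl)oxy]propan-2-yl}tetradeca-2,4,6,8,12-pentaenoate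
Conditions: LiN(SiMe3)2, THF/DMPU, −78 → 0 °C
Reagents that add atoms: ethyl (2E)-4-(diethoxyphosphoryl)-3-methylbut-2-enoate, CCOC(=O)/C=C(C)/CP(=O)(OCC)OCC
Why: Second Horner–Wadsworth–Emmons olefination with the vinylogous ester-stabilised phosphonate anion forms C7=C8 (E) and brings in C8–C11 together with the C9 methyl group.

Step 18
Reactants: 23 ethyl (2E,4E,6E,8E,10S)-3,7,13-trimethyl-10-{2-[(triethylsilyl)oxy]propan-2-yl}tetradeca-2,4,6,8,12-pentaenoate
Product: 24 (2E,4E,6E,8E,10S)-3,7,13-trimethyl-10-{2-[(triethylsilyl)oxy]propan-2-yl}tetradeca-2,4,6,8,12-pentaen-1-ol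
Conditions: i-Bu2AlH, CH2Cl2, −78 °C; then aq potassium sodium tartrate
Reagents that add atoms: none
Why: 1,2-selective ester reduction with i-Bu2AlH gives the allylic alcohol without touching the conjugated tetraene.

Step 19
Reactants: 24 (2E,4E,6E,8E,10S)-3,7,13-trimethyl-10-{2-[(triethylsilyl)oxy]propan-2-yl}tetradeca-2,4,6,8,12-pentaen-1-ol
Product: 25 [(2E,4E,6E,8E,10S)-3,7,13-trimethyl-10-{2-[(triethylsilyl)oxy]propan-2-yl}tetradeca-2,4,6,8,12-pentaen-1-yl]triphenylphosphonium bromide
Conditions: PPh3·HBr, CH2Cl2, 0 °C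
Reagents that add atoms: triphenylphosphine hydrobromide, [Br-].c1ccccc1[PH+](c1ccccc1)c1ccccc1
Why: Allylic ionisation and phosphine capture: the polyenylic primary alcohol ionises readily under the weakly acidic salt and PPh3 attacks the primary terminus C11, which keeps the conjugated all-E tetraene, while the hindered tertiary TES ether should survive the short exposure.

Step 20
Reactants: 25 acyclic-end C20 phosphonium bromide; 26 (2E,4E,6E)-2,7-dimethylocta-2,4,6-trienedial
Product: 28 (2E,4E,6E,8E,10E,12E,14E,16E,18S)-2,7,11,15,21-pentamethyl-18-{2-[(triethylsilyl)oxy]propan-2-yl}docosa-2,4,6,8,10,12,14,16,20-nonaenal, via acyclic-end ylide 27 (not isolated)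
Conditions: NaN(SiMe3)2, THF, −78 °C; added to 26 (3 equiv), −78 → 0 °C
Reagents that add atoms: none
Why: Wittig olefination of a semistabilised polyenyl ylide; inverse addition to an excess of the symmetrical dialdehyde favours mono-olefination and forms C11=C12 mainly E (any Z isomer is equilibrated in step 21).

Step 21
Reactants: 16 ε-end C20 phosphonium bromide; 28 C30 aldehyde
Product: 30 all-E (2S,2'R,6'R) bis-silyl ether of the target (C1–OTES, C4''–OTBDPS), via ε-end ylide 29 (not isolated)
Conditions: NaN(SiMe3)2, THF, −78 → 0 °C; then n-heptane, reflux, Ar, dark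
Reagents that add atoms: none
Why: Wittig olefination joins the two halves at C11'=C12', and the thermal Z to E equilibration of unhindered disubstituted polyene double bonds that is standard for carotenoids should converge on the all-E isomer; the amide base is too weak to deprotonate C6'–H or C2–H, so the three stereocentres persist.

Step 22
Reactants: 30 bis-silyl ether of the target
Product: 31 target, (2S,2'R,6'R)-2'-[(2E)-4-hydroxy-3-methylbut-2-en-1-yl]-2-(3-methylbut-2-en-1-yl)-3,4-didehydro-1,2-dihydro-ε,ψ-caroten-1-ol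
Conditions: Bu4NF, THF, rt, dark
Reagents that add atoms: none
Why: Fluoride-mediated cleavage of both silyl ethers under non-acidic conditions that the polyene, the ε-ring and the tertiary alcohol tolerate gives the target.

## Compound list

1 | 2-methylpropanal | CC(C)C=O | starting material
2 | pent-1-en-3-one | CCC(=O)C=C | starting material
3 | 2,4,4-trimethylcyclohex-2-en-1-one | CC1=CC(C)(C)CCC1=O | intermediate
4 | 2,4,4-trimethylcyclohexa-2,5-dien-1-one | CC1=CC(C)(C)C=CC1=O | intermediate
5 | (5R)-2,4,4-trimethyl-5-vinylcyclohex-2-en-1-one | O=C1C[C@H](C=C)C(C)(C)C=C1C | intermediate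
6 | [(1S)-2,2,4-trimethyl-5-oxocyclohex-3-en-1-yl]acetaldehyde | O=C1C[C@H](CC=O)C(C)(C)C=C1C | intermediate
7 | (2E)-2-methyl-4-[(1S)-2,2,4-trimethyl-5-oxocyclohex-3-en-1-yl]but-2-enal | O=C1C[C@H](C/C=C(\C)C=O)C(C)(C)C=C1C | intermediate
8 | (1R,5S)-5-[(2E)-4-hydroxy-3-methylbut-2-en-1-yl]-2,4,4-trimethylcyclohex-2-en-1-ol (cis) | O[C@@H]1C[C@H](C/C=C(\C)CO)C(C)(C)C=C1C | intermediate
9 | (1R,5S)-5-{(2E)-4-[(tert-butyldiphenylsilyl)oxy]-3-methylbut-2-en-1-yl}-2,4,4-trimethylcyclohex-2-en-1-ol (cis) | O[C@@H]1C[C@H](C/C=C(\C)CO[Si](c2ccccc2)(c2ccccc2)C(C)(C)C)C(C)(C)C=C1C | intermediate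
10 | (2E)-3-methylpent-2-en-4-yn-1-ol | C#C/C(C)=C/CO | starting material
11 | (2E)-3-methylpenta-2,4-dien-1-ol | C=C/C(C)=C/CO | intermediate
12 | (3E)-5-bromo-3-methylpenta-1,3-diene | C=C/C(C)=C/CBr | intermediate
13 | C4'-O-[(2E)-3-methylpenta-2,4-dien-1-yl] ether of 9 (not isolated) | C=C/C(C)=C/CO[C@@H]1C[C@H](C/C=C(\C)CO[Si](c2ccccc2)(c2ccccc2)C(C)(C)C)C(C)(C)C=C1C | intermediate
14 | C7'-lithio derivative of 13 (not isolated) | C=C/C(C)=C/C([Li])O[C@@H]1C[C@H](C/C=C(\C)CO[Si](c2ccccc2)(c2ccccc2)C(C)(C)C)C(C)(C)C=C1C | intermediate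
15 | (2E)-1-[(1R,5R)-5-{(2E)-4-[(tert-butyldiphenylsilyl)oxy]-3-methylbut-2-en-1-yl}-2,6,6-trimethylcyclohex-2-en-1-yl]-3-methylpenta-2,4-dien-1-ol, both C7' epimers | C=C/C(C)=C/C(O)[C@@H]1C(C)=CC[C@H](C/C=C(\C)CO[Si](c2ccccc2)(c2ccccc2)C(C)(C)C)C1(C)C | intermediate
16 | ε-end C20 salt, [(2E,4E)-5-[(1R,5R)-5-{(2E)-4-[(tert-butyldiphenylsilyl)oxy]-3-methylbut-2-en-1-yl}-2,6,6-trimethylcyclohex-2-en-1-yl]-3-methylpenta-2,4-dien-1-yl]triphenylphosphonium bromide | [Br-].c1ccccc1[P+](c1ccccc1)(c1ccccc1)C/C=C(C)/C=C/[C@@H]1C(C)=CC[C@H](C/C=C(\C)CO[Si](c2ccccc2)(c2ccccc2)C(C)(C)C)C1(C)C | intermediate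
17 | (R)-lavandulol, (2R)-5-methyl-2-(prop-1-en-2-yl)hex-4-en-1-ol | CC(C)=CC[C@@H](CO)C(C)=C | starting material
18 | (2S)-2-(2-hydroxypropan-2-yl)-5-methylhex-4-en-1-ol | CC(C)=CC[C@@H](CO)C(C)(C)O | intermediate
19 | bis(triethylsilyl) ether of 18 (2S) | CC(C)=CC[C@@H](CO[Si](CC)(CC)CC)C(C)(C)O[Si](CC)(CC)CC | intermediate
20 | (2R)-5-methyl-2-{2-[(triethylsilyl)oxy]propan-2-yl}hex-4-enal | CC(C)=CC[C@@H](C=O)C(C)(C)O[Si](CC)(CC)CC | intermediate
21 | (2E,4E,6S)-3,9-dimethyl-6-{2-[(triethylsilyl)oxy]propan-2-yl}deca-2,4,8-trienenitrile | CC(C)=CC[C@@H](/C=C/C(C)=C/C#N)C(C)(C)O[Si](CC)(CC)CC | intermediate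
22 | (2E,4E,6S)-3,9-dimethyl-6-{2-[(triethylsilyl)oxy]propan-2-yl}deca-2,4,8-trienal | CC(C)=CC[C@@H](/C=C/C(C)=C/C=O)C(C)(C)O[Si](CC)(CC)CC | intermediate
23 | ethyl (2E,4E,6E,8E,10S)-3,7,13-trimethyl-10-{2-[(triethylsilyl)oxy]propan-2-yl}tetradeca-2,4,6,8,12-pentaenoate | CC(C)=CC[C@@H](/C=C/C(C)=C/C=C/C(C)=C/C(=O)OCC)C(C)(C)O[Si](CC)(CC)CC | intermediate
24 | (2E,4E,6E,8E,10S)-3,7,13-trimethyl-10-{2-[(triethylsilyl)oxy]propan-2-yl}tetradeca-2,4,6,8,12-pentaen-1-ol | CC(C)=CC[C@@H](/C=C/C(C)=C/C=C/C(C)=C/CO)C(C)(C)O[Si](CC)(CC)CC | intermediate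
25 | acyclic-end C20 salt, [(2E,4E,6E,8E,10S)-3,7,13-trimethyl-10-{2-[(triethylsilyl)oxy]propan-2-yl}tetradeca-2,4,6,8,12-pentaen-1-yl]triphenylphosphonium bromide | [Br-].CC(C)=CC[C@@H](/C=C/C(C)=C/C=C/C(C)=C/C[P+](c1ccccc1)(c1ccccc1)c1ccccc1)C(C)(C)O[Si](CC)(CC)CC | intermediate
26 | (2E,4E,6E)-2,7-dimethylocta-2,4,6-trienedial | O=C/C(C)=C/C=C/C=C(C)/C=O | starting material
27 | ylide of 25 (not isolated) | CC(C)=CC[C@@H](/C=C/C(C)=C/C=C/C(C)=C/C=P(c1ccccc1)(c1ccccc1)c1ccccc1)C(C)(C)O[Si](CC)(CC)CC | intermediate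
28 | C30 aldehyde, (2E,4E,6E,8E,10E,12E,14E,16E,18S)-2,7,11,15,21-pentamethyl-18-{2-[(triethylsilyl)oxy]propan-2-yl}docosa-2,4,6,8,10,12,14,16,20-nonaenal | CC(C)=CC[C@@H](/C=C/C(C)=C/C=C/C(C)=C/C=C/C(C)=C/C=C/C=C(C)/C=O)C(C)(C)O[Si](CC)(CC)CC | intermediate
29 | ylide of 16 (not isolated) | c1ccccc1P(c1ccccc1)(c1ccccc1)=C/C=C(C)/C=C/[C@@H]1C(C)=CC[C@H](C/C=C(\C)CO[Si](c2ccccc2)(c2ccccc2)C(C)(C)C)C1(C)C | intermediate
30 | all-E (2S,2'R,6'R) bis-silyl ether of the target (C1–OTES, C4''–OTBDPS) | CC(C)=CC[C@@H](/C=C/C(C)=C/C=C/C(C)=C/C=C/C(C)=C/C=C/C=C(C)/C=C/C=C(C)/C=C/[C@@H]1C(C)=CC[C@H](C/C=C(\C)CO[Si](c2ccccc2)(c2ccccc2)C(C)(C)C)C1(C)C)C(C)(C)O[Si](CC)(CC)CC | intermediate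
31 | CNP0409952.1, (2S,2'R,6'R)-2'-[(2E)-4-hydroxy-3-methylbut-2-en-1-yl]-2-(3-methylbut-2-en-1-yl)-3,4-didehydro-1,2-dihydro-ε,ψ-caroten-1-ol | CC(C)=CC[C@@H](/C=C/C(C)=C/C=C/C(C)=C/C=C/C(C)=C/C=C/C=C(C)/C=C/C=C(C)/C=C/[C@@H]1C(C)=CC[C@H](C/C=C(\C)CO)C1(C)C)C(C)(C)O | target

## Step count and risks

Total step count: 22.
Longest linear sequence: 11 steps (1–7, 10, 11, 21, 22). The sequence 12–22 has the same length.

Steps most likely to fail:

1. **Step 10 (key step).** Bond formation at the neopentyl C6', on the face syn to the C2' chain, may be slow. A [1,2]-shift, 1,4-elimination of the ring alkoxide or addition of n-BuLi to the diene could then take over.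
   Fallback (intermolecular allylboration in place of the tethered carbanion): it sets out from 9 and 11 and comes back at 15. Mitsunobu inversion of 9 with acetic acid (PPh3, DIAD, THF) gives the trans-configured allylic acetate F1. Pd(dba)2-catalysed borylation with B2pin2 (DMSO, 50 °C) proceeds by ionisation with inversion and boron transfer with retention at the less hindered terminus C4', and gives the cis-configured allylboronate F2. Oxidation of 11 with MnO2 gives (2E)-3-methylpenta-2,4-dienal F3. F2 and F3 combine in toluene (rt to 60 °C) through the closed six-membered transition state of an allylboration. C6'–C7' forms on the boron-bearing face while the alkene shifts to C4'=C5', and aqueous work-up gives 15.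

2. **Step 3.** Conversion may be low or facial selection poor, because the β-carbon of the enone is flanked by the quaternary C1'.
   Fallback (racemic addition and enzymatic resolution in place of asymmetric catalysis): it sets out from 4 and comes back at 5. CuBr·SMe2-catalysed addition of vinylmagnesium bromide (THF, −40 °C) gives racemic 2,4,4-trimethyl-5-vinylcyclohex-2-en-1-one F4. Luche reduction gives the racemic cis-2,4,4-trimethyl-5-vinylcyclohex-2-en-1-ol F5. Acylation with vinyl acetate and Candida antarctica lipase B (MTBE, rt) is expected to convert the (1R)-carbinol only, giving the (1R,5R)-acetate F6, which is separated from the unreacted enantiomer. K2CO3/MeOH gives the (1R,5R)-alcohol F7, and MnO2 oxidation returns 5.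

3. **Step 4.** Oxidation of the hindered vinyl group may be slow, or regiocontrol may be lost toward Markovnikov oxidation.
   Fallback (hydroboration and two-stage oxidation in place of direct oxidation): it sets out from 5 and comes back at 6. RhCl(PPh3)3-catalysed hydroboration with pinacolborane (THF, rt), to which the cyclic s-trans enone is inert, gives the primary pinacol boronate F8. NaBO3·4H2O (THF/H2O) gives the primary alcohol F9, and Dess–Martin periodinane (CH2Cl2, NaHCO3) returns 6.

## Further compounds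

F1 | step 10 | (1S,5S)-5-{(2E)-4-[(tert-butyldiphenylsilyl)oxy]-3-methylbut-2-en-1-yl}-2,4,4-trimethylcyclohex-2-en-1-yl acetate (acetate trans to the C2' chain) | CC(=O)O[C@H]1C[C@H](C/C=C(\C)CO[Si](c2ccccc2)(c2ccccc2)C(C)(C)C)C(C)(C)C=C1C
F2 | step 10 | 2-[(1R,5R)-5-{(2E)-4-[(tert-butyldiphenylsilyl)oxy]-3-methylbut-2-en-1-yl}-2,4,4-trimethylcyclohex-2-en-1-yl]-4,4,5,5-tetramethyl-1,3,2-dioxaborolane (boron cis to the C2' chain) | CC1(C)OB(OC1(C)C)[C@@H]1C[C@H](C/C=C(\C)CO[Si](c2ccccc2)(c2ccccc2)C(C)(C)C)C(C)(C)C=C1C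
F3 | step 10 | (2E)-3-methylpenta-2,4-dienal | C=C/C(C)=C/C=O
F4 | step 3 | racemic 2,4,4-trimethyl-5-vinylcyclohex-2-en-1-one | C=CC1CC(=O)C(C)=CC1(C)C
F5 | step 3 | racemic cis-2,4,4-trimethyl-5-vinylcyclohex-2-en-1-ol | C=CC1CC(O)C(C)=CC1(C)C
F6 | step 3 | (1R,5R)-2,4,4-trimethyl-5-vinylcyclohex-2-en-1-yl acetate | CC(=O)O[C@@H]1C[C@H](C=C)C(C)(C)C=C1C
F7 | step 3 | (1R,5R)-2,4,4-trimethyl-5-vinylcyclohex-2-en-1-ol | O[C@@H]1C[C@H](C=C)C(C)(C)C=C1C
F8 | step 4 | (5S)-2,4,4-trimethyl-5-[2-(4,4,5,5-tetramethyl-1,3,2-dioxaborolan-2-yl)ethyl]cyclohex-2-en-1-one | O=C1C[C@H](CCB2OC(C)(C)C(C)(C)O2)C(C)(C)C=C1C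
F9 | step 4 | (5S)-5-(2-hydroxyethyl)-2,4,4-trimethylcyclohex-2-en-1-one | O=C1C[C@H](CCO)C(C)(C)C=C1C
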